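The cycloheptene is closed between C5 and C6 by ring-closing metathesis, in a 10-step linear route from commercial materials; nothing here has been run, so every outcome is stated as an expectation.

Carotane locants: C1 (methyl-bearing fusion carbon), C4 (isopropyl carbinol), C5 (fusion CH), C6 (ester carbinol), C8 (methyl carbinol), C9=C10 (ring olefin). With a ketone at C4, the C4–C5–C6 array is an aldol retron and the C5–C6 bond belongs to the seven-membered ring only. That ring is therefore closed between C5 and C6 by ring-closing metathesis, as the C5=C6 bond of a 2-alkylidenecyclopentanone. The precursor is a monocyclic 2-methylidenecyclopentanone whose quaternary C1 carries a Z-dienyl chain ending in the C6 vinyl group. A hydrosilylation tethered to the C8 hydroxyl then places H on C5 and O on C6 from one face, which fixes the trans ring fusion; isopropyl addition at C4 follows.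

Key step: step 6

Remark: C1–C10 in the Why lines are the carotane locants defined above, while names use azulene or cyclopentanone locants; the enantiomers of the chiral catalysts in steps 1 and 3 are assumed to be those that give the R carbinol and the S quaternary ketone, and the antipode is used if the sense of induction proves opposite.

Step 1
Reactants: 1 4-(trimethylsilyl)but-3-yn-2-one; 2 diisopropyl allylboronate
Product: 3 (3R)-3-methyl-1-(trimethylsilyl)hex-5-en-1-yn-3-ol
Conditions: (S)-3,3′-Br2-BINOL (15 mol %), PhCF3/PhMe, −35 °C; aq. work-up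
Reagents that add atoms: none
Why: Diol-catalysed asymmetric allylboration of a ketone, in which the binaphthol exchanges with one isopropoxy group and the activated allylboronate transfers allyl through a closed chair transition state with the alkynyl group equatorial, so that one face of the ynone is attacked and the R tertiary carbinol (C8) should result.

Step 2
Reactants: 3 (3R)-3-methyl-1-(trimethylsilyl)hex-5-en-1-yn-3-ol; 4 3-ethoxycyclopent-2-en-1-one
Product: 7 3-[(3R)-3-hydroxy-3-methylhex-5-en-1-yn-1-yl]cyclopent-2-en-1-one, via dilithium alkoxide acetylide 5 (not isolated), via dilithium bis-alkoxide adduct 6 (not isolated)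
Conditions: MeLi·LiBr (2.2 equiv), THF, 0 °C to rt; then 4, −78 to 0 °C; then 1 M HCl, 0 °C
Reagents that add atoms: water, O
Why: Stork–Danheiser sequence, in which methyllithium deprotonates the alcohol and cleaves the alkynyl–silicon bond, the lithium acetylide adds 1,2 to the vinylogous ester, and acid hydrolysis of the enol ether with loss of ethanol transposes the carbonyl to the 3-alkynyl enone without touching C8.

Step 3
Reactants: 7 3-[(3R)-3-hydroxy-3-methylhex-5-en-1-yn-1-yl]cyclopent-2-en-1-one
Product: 9 (3S)-2-[(dimethylamino)methyl]-3-[(3R)-3-hydroxy-3-methylhex-5-en-1-yn-1-yl]-3-methylcyclopentan-1-one (C2 epimers), via bromomagnesium enolate alkoxide 8 (not isolated)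
Conditions: MeMgBr (2.5 equiv), Cu(OTf)2 (6 mol %), chiral N-mesityl N′-hydroxyalkyl imidazolinium hexafluorophosphate (NHC precursor, 8 mol %), Et2O, −30 °C; then CH2=NMe2+ I−, THF, −30 °C to rt
Reagents that add atoms: methylmagnesium bromide, C[Mg]Br; N,N-dimethylmethyleneiminium iodide (Eschenmoser salt), C=[N+](C)C.[I-]
Why: Copper-catalysed asymmetric conjugate addition of a Grignard reagent with an NHC ligand, which on alkynyl-substituted cyclic enones should add 1,4 and set the quaternary C1 under catalyst control (the hydroxyl rides as its magnesium alkoxide), followed by Mannich trapping of the regiodefined magnesium enolate at C5.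

Step 4
Reactants: 9 (3S)-2-[(dimethylamino)methyl]-3-[(3R)-3-hydroxy-3-methylhex-5-en-1-yn-1-yl]-3-methylcyclopentan-1-one
Product: 10 (3R)-2-[(dimethylamino)methyl]-3-[(1Z,3R)-3-hydroxy-3-methylhexa-1,5-dien-1-yl]-3-methylcyclopentan-1-one (C2 epimers)
Conditions: H2 (1 atm), Pd/CaCO3 poisoned with Pb(OAc)2 (Lindlar catalyst), quinoline, EtOAc, rt, stopped after one equivalent of H2
Reagents that add atoms: none
Why: Lindlar semihydrogenation delivers H2 syn to the alkyne and so should give the Z C9=C10 olefin that the seven-membered ring requires, the poisoned catalyst sparing the terminal vinyl group and the ketone.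

Step 5
Reactants: 10 (3R)-2-[(dimethylamino)methyl]-3-[(1Z,3R)-3-hydroxy-3-methylhexa-1,5-dien-1-yl]-3-methylcyclopentan-1-one
Product: 12 (3R)-3-[(1Z,3R)-3-hydroxy-3-methylhexa-1,5-dien-1-yl]-3-methyl-2-methylidenecyclopentan-1-one, via trimethylammonium iodide 11 (not isolated)
Conditions: MeI, Et2O, rt; then aq. NaHCO3, CH2Cl2, rt
Reagents that add atoms: none
Why: Exhaustive N-methylation of the Mannich base and E1cB (Hofmann-type) loss of trimethylamine from the β-ammonium ketone unveil the 2-methylidene ketone at C5 only, because the aminomethyl group was placed there by the enolate trapping.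

Step 6
Reactants: 12 (3R)-3-[(1Z,3R)-3-hydroxy-3-methylhexa-1,5-dien-1-yl]-3-methyl-2-methylidenecyclopentan-1-one
Product: 13 (3aR,6R)-6-hydroxy-3a,6-dimethyl-3,3a,6,7-tetrahydroazulen-1(2H)-one
Conditions: second-generation Grubbs catalyst (H2IMes)(PCy3)Cl2Ru=CHPh (5 mol %), CH2Cl2 (0.005 M), 40 °C
Reagents that add atoms: none
Why: The ruthenium alkylidene should form at the unhindered C6 vinyl group, add [2+2] to the 2-methylidene olefin at C5 and cyclorevert from the ruthenacyclobutane with loss of ethene, leaving the C5=C6 double bond. The closest known reaction type is ring-closing metathesis of an α-methylene ketone with a terminal olefin to a cyclic 2-alkylidene ketone. The seven-membered ring closes by olefin metathesis as a cyclohepta-1,4-diene in which the new C5=C6 bond is endocyclic to the seven-membered ring and exocyclic to the cyclopentanone. No stereocentre is formed; C1 and C8 are untouched and the geometry of the new olefin is fixed by the ring. The step needs cyclisation to win over oligomerisation and over reaction at C9=C10: high dilution, the Z C9=C10 bond and the quaternary C1 and C8 hold the two termini together, and metathesis at the flanked C9=C10 bond could only give a three- or four-membered ring.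

Step 7
Reactants: 13 (3aR,6R)-6-hydroxy-3a,6-dimethyl-3,3a,6,7-tetrahydroazulen-1(2H)-one
Product: 16 (3aR,6R,8S,8aS)-6,8-dihydroxy-3a,6-dimethyl-3,3a,6,7,8,8a-hexahydroazulen-1(2H)-one, via dimethylsilyl ether 14 (not isolated), via oxasilolane 15 (not isolated)
Conditions: (HMe2Si)2NH, 60 °C, then evaporation; Pt2[(CH2=CHSiMe2)2O]3 (Karstedt catalyst, 1 mol %), PhMe, 60 °C; then KF, KHCO3, 30% H2O2, THF/MeOH, rt
Reagents that add atoms: hydrogen peroxide, OO
Why: Tamao-type intramolecular hydrosilylation and Tamao–Fleming oxidation, in which the C8 hydroxyl is silylated, platinum adds Si–H syn across C5=C6 in the 5-exo sense (Si to C6, H to C5) on the face of the C8 oxygen, and stereoretentive oxidation of the C–Si bond should give the C6 carbinol cis to the C8 hydroxyl and the C5 hydrogen trans to the C1 methyl, that is, the trans ring fusion.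

Step 8
Reactants: 16 (3aR,6R,8S,8aS)-6,8-dihydroxy-3a,6-dimethyl-3,3a,6,7,8,8a-hexahydroazulen-1(2H)-one
Product: 17 (1R,3aR,6R,8S,8aS)-3a,6-dimethyl-1-(propan-2-yl)-1,2,3,3a,6,7,8,8a-octahydroazulene-1,6,8-triol
Conditions: i-PrMgCl (5 equiv), CeCl3 (5 equiv), THF, −78 °C; aq. NH4Cl
Reagents that add atoms: isopropylmagnesium chloride, CC(C)[Mg]Cl
Why: Organocerium 1,2-addition suppresses enolisation and reduction, and the isopropyl group should enter the cyclopentanone from the face opposite the C5–C6 bond and the C1 methyl (the face left open by a C6 alkoxide chelate), so that the C4 hydroxyl ends cis to C6.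

Step 9
Reactants: 17 (1R,3aR,6R,8S,8aS)-3a,6-dimethyl-1-(propan-2-yl)-1,2,3,3a,6,7,8,8a-octahydroazulene-1,6,8-triol; 18 4-(acetyloxy)benzoyl chloride
Product: 19 (1R,3aR,6R,8S,8aS)-1,6-dihydroxy-3a,6-dimethyl-1-(propan-2-yl)-1,2,3,3a,6,7,8,8a-octahydroazulen-8-yl 4-(acetyloxy)benzoate
Conditions: pyridine, DMAP (cat.), CH2Cl2, 0 °C to rt
Reagents that add atoms: none
Why: DMAP-catalysed acylation by the acid chloride should take the only secondary hydroxyl (C6) and leave the two tertiary hydroxyls untouched, no stereocentre being affected.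

Step 10
Reactants: 19 (1R,3aR,6R,8S,8aS)-1,6-dihydroxy-3a,6-dimethyl-1-(propan-2-yl)-1,2,3,3a,6,7,8,8a-octahydroazulen-8-yl 4-(acetyloxy)benzoate
Product: 20 (1R,3aR,6R,8S,8aS)-1,6-dihydroxy-3a,6-dimethyl-1-(propan-2-yl)-1,2,3,3a,6,7,8,8a-octahydroazulen-8-yl 4-hydroxybenzoate
Conditions: K2CO3 (1.5 equiv), MeOH, 0 °C; aq. NH4Cl
Reagents that add atoms: none
Why: Base-mediated methanolysis (transesterification) cleaves the aryl acetate far faster than the hindered benzoate, which is further deactivated once the phenoxide has formed.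

Compound list
1 | 4-(trimethylsilyl)but-3-yn-2-one | CC(=O)C#C[Si](C)(C)C | starting material
2 | diisopropyl allylboronate (dipropan-2-yl prop-2-en-1-ylboronate) | C=CCB(OC(C)C)OC(C)C | starting material
3 | (3R)-3-methyl-1-(trimethylsilyl)hex-5-en-1-yn-3-ol | C[Si](C)(C)C#C[C@](C)(O)CC=C | intermediate
4 | 3-ethoxycyclopent-2-en-1-one | CCOC1=CC(=O)CC1 | starting material
5 | dilithium alkoxide acetylide of (3R)-3-methylhex-5-en-1-yn-3-ol (not isolated) | [Li]C#C[C@](C)(O[Li])CC=C | intermediate
6 | dilithium bis-alkoxide of 3-ethoxy-1-[(3R)-3-hydroxy-3-methylhex-5-en-1-yn-1-yl]cyclopent-2-en-1-ol, carbinol epimers (not isolated) | CCOC1=CC(O[Li])(C#C[C@](C)(O[Li])CC=C)CC1 | intermediate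
7 | 3-[(3R)-3-hydroxy-3-methylhex-5-en-1-yn-1-yl]cyclopent-2-en-1-one | O=C1CCC(C#C[C@](C)(O)CC=C)=C1 | intermediate
8 | bis(bromomagnesium) enolate alkoxide of (3S)-3-[(3R)-3-hydroxy-3-methylhex-5-en-1-yn-1-yl]-3-methylcyclopentan-1-one, enolised towards C2 (not isolated) | C[C@]1(C#C[C@](C)(O[Mg]Br)CC=C)CCC(O[Mg]Br)=C1 | intermediate
9 | (3S)-2-[(dimethylamino)methyl]-3-[(3R)-3-hydroxy-3-methylhex-5-en-1-yn-1-yl]-3-methylcyclopentan-1-one (C2 epimers) | O=C1C(CN(C)C)[C@@](C)(C#C[C@](C)(O)CC=C)CC1 | intermediate
10 | (3R)-2-[(dimethylamino)methyl]-3-[(1Z,3R)-3-hydroxy-3-methylhexa-1,5-dien-1-yl]-3-methylcyclopentan-1-one (C2 epimers) | O=C1C(CN(C)C)[C@@](C)(/C=C\[C@](C)(O)CC=C)CC1 | intermediate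
11 | trimethylammonium iodide of 10 (not isolated) | O=C1C(C[N+](C)(C)C)[C@@](C)(/C=C\[C@](C)(O)CC=C)CC1.[I-] | intermediate
12 | (3R)-3-[(1Z,3R)-3-hydroxy-3-methylhexa-1,5-dien-1-yl]-3-methyl-2-methylidenecyclopentan-1-one | O=C1C(=C)[C@@](C)(/C=C\[C@](C)(O)CC=C)CC1 | intermediate
13 | (3aR,6R)-6-hydroxy-3a,6-dimethyl-3,3a,6,7-tetrahydroazulen-1(2H)-one | O=C1CC[C@]2(C)C=C[C@](C)(O)CC=C12 | intermediate
14 | (3aR,6R)-6-[(dimethylsilyl)oxy]-3a,6-dimethyl-3,3a,6,7-tetrahydroazulen-1(2H)-one (not isolated) | O=C1CC[C@]2(C)C=C[C@](C)(O[SiH](C)C)CC=C12 | intermediate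
15 | oxasilolane of the (3aR,6R,8S,8aR)-hexahydroazulen-1(2H)-one: dimethylsilylene bridging the C6 oxygen and C8, with 8a-H cis to both (not isolated) | O=C1CC[C@]2(C)C=C[C@]3(C)O[Si](C)(C)[C@@H](C3)[C@H]21 | intermediate
16 | (3aR,6R,8S,8aS)-6,8-dihydroxy-3a,6-dimethyl-3,3a,6,7,8,8a-hexahydroazulen-1(2H)-one | O=C1CC[C@]2(C)C=C[C@](C)(O)C[C@H](O)[C@H]21 | intermediate
17 | (1R,3aR,6R,8S,8aS)-3a,6-dimethyl-1-(propan-2-yl)-1,2,3,3a,6,7,8,8a-octahydroazulene-1,6,8-triol | CC(C)[C@]1(O)CC[C@]2(C)C=C[C@](C)(O)C[C@H](O)[C@H]21 | intermediate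
18 | 4-(acetyloxy)benzoyl chloride | CC(=O)Oc1ccc(cc1)C(Cl)=O | starting material
19 | (1R,3aR,6R,8S,8aS)-1,6-dihydroxy-3a,6-dimethyl-1-(propan-2-yl)-1,2,3,3a,6,7,8,8a-octahydroazulen-8-yl 4-(acetyloxy)benzoate | CC(C)[C@]1(O)CC[C@]2(C)C=C[C@](C)(O)C[C@H](OC(=O)c3ccc(OC(C)=O)cc3)[C@H]21 | intermediate
20 | (1R,3aR,6R,8S,8aS)-1,6-dihydroxy-3a,6-dimethyl-1-(propan-2-yl)-1,2,3,3a,6,7,8,8a-octahydroazulen-8-yl 4-hydroxybenzoate | CC(C)[C@]1(O)CC[C@]2(C)C=C[C@](C)(O)C[C@H](OC(=O)c3ccc(O)cc3)[C@H]21 | target

Total step count: 10. Longest linear sequence: 10 steps (1 to 20).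

Steps most likely to fail

1. Step 7. The platinum catalyst may add the Si–H bond to the less substituted C9=C10 olefin or to the conjugated carbonyl, or the trisubstituted C5=C6 bond may not insert at all. The fallback sets out from 13 and comes back at 16. Weitz–Scheffer epoxidation (30% H2O2, NaOH, MeOH, 0 °C), in which the hydroperoxide is guided by the free C8 hydroxyl and the oxirane closes on C5 opposite the C1 methyl, should give (3aR,6R,8S,8aR)-8,8a-epoxy-6-hydroxy-3a,6-dimethyl-3,3a,6,7,8,8a-hexahydroazulen-1(2H)-one F1. SmI2 in THF/MeOH at −90 °C should then cleave the α carbon–oxygen bond, and low-temperature protonation of the samarium enolate opposite the C1 methyl should return 16.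

2. Step 3. The methyl group may add in the 1,6 sense across the enyne (allenyl enolate), or facial discrimination may be eroded on the five-membered enone that carries a magnesium alkoxide. The fallback sets out from 7 and comes back at 10. The alkyne is semihydrogenated first (H2, Lindlar catalyst, quinoline) to 3-[(1Z,3R)-3-hydroxy-3-methylhexa-1,5-dien-1-yl]cyclopent-2-en-1-one F2, a cross-conjugated dienone for which 1,4-addition of Grignard reagents under copper–NHC catalysis is the established course. Methyl addition and trapping of the bromomagnesium enolate alkoxide F3 with the iminium salt should then give 10 directly.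

3. Step 8. The secondary Grignard reagent may enolise or reduce the hindered ketone, or the aldolate may open by retro-aldol cleavage before addition. The fallback sets out from 16 and comes back at 17. 2-Propenylmagnesium bromide with CeCl3 (an sp2 nucleophile that is not a hydride donor) should give (1S,3aR,6R,8S,8aS)-3a,6-dimethyl-1-(prop-1-en-2-yl)-1,2,3,3a,6,7,8,8a-octahydroazulene-1,6,8-triol F4. Its 1,1-disubstituted olefin is then hydrogenated with H2 and RhCl(PPh3)3 in benzene, the C9=C10 bond between two quaternary carbons being left, to reach 17.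

Further compounds
F1 | step 7 | (3aR,6R,8S,8aR)-8,8a-epoxy-6-hydroxy-3a,6-dimethyl-3,3a,6,7,8,8a-hexahydroazulen-1(2H)-one | O=C1CC[C@]2(C)C=C[C@](C)(O)C[C@@H]3O[C@@]321
F2 | step 3 | 3-[(1Z,3R)-3-hydroxy-3-methylhexa-1,5-dien-1-yl]cyclopent-2-en-1-one | O=C1CCC(/C=C\[C@](C)(O)CC=C)=C1
F3 | step 3 | bis(bromomagnesium) enolate alkoxide of (3R)-3-[(1Z,3R)-3-hydroxy-3-methylhexa-1,5-dien-1-yl]-3-methylcyclopentan-1-one, enolised towards C2 | C[C@]1(/C=C\[C@](C)(O[Mg]Br)CC=C)CCC(O[Mg]Br)=C1
F4 | step 8 | (1S,3aR,6R,8S,8aS)-3a,6-dimethyl-1-(prop-1-en-2-yl)-1,2,3,3a,6,7,8,8a-octahydroazulene-1,6,8-triol | C=C(C)[C@]1(O)CC[C@]2(C)C=C[C@](C)(O)C[C@H](O)[C@H]21
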